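Lifetimes can be counted here. The larch run keeps 67.1% of its starting material at 6.00 min, which makes 0.399 lifetimes. This lifetime count, minus the natural logarithm of the fraction of starting material left, is the quantity carried through.

in all of them: starting material 0.25 M

| flask | reagent | remark | time |
|---|---|---|---|
| larch | 0.63 M | run made earlier |  |
| cedar | 0.99 M | run made earlier |  |
| alpha | 0.500 M |  | 8.0 min |
| eta | 0.650 M |  | 8.0 min |

| run | time / min | starting material / % | product / % |
|---|---|---|---|
| larch | 0.417 | 98.1 | 1.9 |
| larch | 0.667 | 97.0 | 4.5 |
| larch | 1.33 | 91.5 | 3.2 |
| larch | 2.00 | 88.8 | 5.5 |
| larch | 3.00 | 83.4 | 6.9 |
| larch | 6.00 | 67.1 | 17.9 |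
| cedar | 0.417 | 94.9 | 1.6 |
| cedar | 1.00 | 90.7 | 4.1 |
| cedar | 2.00 | 80.8 | 11.7 |
| cedar | 3.00 | 71.8 | 15.0 |
| cedar | 4.00 | 66.4 | 17.4 |
| cedar | 6.00 | 49.8 | 26.3 |

(standard deviation of a reading: 1 percentage point)

- what was read earlier has a scatter of 1 percentage point, one standard deviation
- what has gone from starting material into another species counts as reacted, even if it can come back

- part of the starting material that has reacted at the end, alpha
- part of the starting material that has reacted at the end, eta
- what raising the concentration of reagent from its lowest to its highest value here does to the part of the starting material that has reacted (changes below 5 percentage points count as none) (it falls / it rises / no change)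

In larch the count stood at 0.182 at 3.00 min, so doubling the time gave twice the count. The loss therefore reads as first order with reagent in excess, a pseudo-first-order loss, and the count should follow the dose, meaning reagent charged times time. The cedar run tests this: its dose is 1.57 times that of larch, and its count, 0.697, is 1.75 times as large. As a reading, cedar runs ahead of its dose.

Alpha differs from larch in two settings, with a fraction 0.794 of the reagent of larch but 1.33 times its time. Together these give 1.06 times the dose of larch, so alpha should end a little beyond larch. The reckoning made here gives alpha a count of 0.422, hence 34.4% reacted. Eta gets 0.549, hence 42.2%, a rise of 7.8 percentage points, which is more than the margin.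

The forecast, a little lower than this reckoning, gives 32% for alpha and 41% for eta, says it rises, and rests on this: “Loss of starting material looks first order over these runs”.

The flask gives 34.7% for alpha and 43.9% for eta: it rises, by 9.2 points.

    starting material + reagent + released group → product + 2 released group (k = 0.121 M⁻² s⁻¹)
    starting material + reagent → product + released group (k = 8.55 × 10⁻⁴ M⁻¹ s⁻¹)
    starting material + released group ⇌ idle adduct, settled at all times (K = 110 M⁻¹)
    released group → by-product carried off (k = 0.00412 s⁻¹)

Alpha's count from that result is 0.426, beside the 0.422 reckoned. For alpha read at 3.0 min the same reckoning gives a count of 0.158, hence 14.6% reacted, and that flask gives 14.3%. In alpha at 8.00 min, the direct step of starting material with reagent uses starting material 3.1 times as fast as the step helped by released group, and the half-life of starting material by that direct step, 30 min, is long against the 8.0 min of the run. Alpha at that time holds 65.3% starting material, 18.2% product and 16.5% idle adduct.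

The data are calculated from invented constants, and the scatter is random.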